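## The problem

Formosanatin D (24) is a flat pentacycle. A chromone (rings A and C) is joined to ring B through the C3–C1' bond and the C2–O–C2' bridge of a furan. Ring A carries a saturated 2,2-dimethylpyran (ring E) on C7–O/C8, and ring B carries a 2,2-dimethyl-2H-pyran (ring D; O1''–C2''–C3''=C4'', with C4'' on C3') on C4'–O/C3'. There is no stereocentre, so the task is purely regiochemical. Ring B is pentasubstituted (C1' carbon, C2' oxygen, C3' carbon, C4' oxygen, C5' hydroxyl, C6' hydrogen), and ring A needs its three oxygens told apart as the pyranone oxygen, the free 5-hydroxyl and the ring E ether. Rings D and E differ only by the C3''=C4'' double bond, so that alkene must come from a handle placed on ring D alone, not from a late unselective dehydrogenation. The chromene is sensitive to strong acid, electrophiles and hydrogenation, C2 is a ketene-acetal-type carbon open to nucleophiles, and the 2',5'-dioxygenated ring B is easily over-oxidised to a quinone. Any 2'-hydroxyisoflavone met on the way is known to rearrange under base to a 3-aroylbenzofuran. The feature that invites the key step is the pattern on ring B: para oxygens on C2' and C5', hydrogen on C6', the chromone on C1', and the enol ether carbons of ring D on C3'/C4'. This is the hydroquinone monoether that results when a carbene carbon (C5'), carbon monoxide (C2'), an alkyne (C1', C6') and an alkenyl unit (C3', C4') are joined on zerovalent chromium.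

## Retrosynthesis

**24 from 23.** The O–CH3 bond at C5 and the O–CH(CH3)2 bond at C5' are cut last, leading to diether 23. One reagent, BCl3, can remove both: the methyl ether through chelation to the C4 carbonyl, the isopropyl ether because secondary alkyl aryl ethers ionise readily. A methyl ether at C5' would need far harsher Lewis acids that the chromene would not survive, and a benzyl ether would tempt hydrogenolysis. The forward step must spare the chromene and the two tertiary alkyl aryl ether bonds.

**23 from 22 and 21.** The C3''=C4'' double bond is traced to a benzylic oxygen on C4'': dehydration of alcohol 22, which comes from silyl ether 21. This oxygen is the only difference between rings D and E, so regioselective alkene formation becomes a trivial matter. It also keeps the acid- and oxidant-sensitive chromene out of every oxidative step. The alternative, dehydrogenating a plain chroman, could not distinguish ring D from ring E.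

**21 from 20.** The furan is opened at the O–C2 bond, giving the 2'-hydroxyisoflavone 20. Oxidative closure of such phenols onto C2 is an established way to coumaronochromones and needs no prior activation of C2. The closure must be done while the C5' oxygen is still alkylated. A free 2',5'-hydroquinone would simply be oxidised to the quinone, and the route through quinone, reduction and re-oxidation is therefore avoided. The medium has to stay neutral, because base would divert 20 to an aroylbenzofuran.

**20 from 9 and 18.** Ring B is taken apart at C5'–C6', C1'–C2' and C2'–C3' (and the C2' oxygen is traced to carbon monoxide). This leaves the 3-ethynylchromone 9 and the alkenyl(isopropoxy)carbene complex 18. Cutting the biaryl-type C3–C1' bond instead would leave a pentasubstituted arene to be made separately. This cut writes all six positions in one step from two much simpler partners and puts the new hydroxyl on C2', beside the chromone. The forward reaction needs regioselective alkyne insertion and carbonyl insertion, both typical of terminal alkynes with alkenyl carbene complexes.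

**18 from 16, 12, 13 and back to 10.** The carbene carbon–oxygen bond and the carbene carbon–ring bond are cut. Complex 18 comes from ammonium acylchromate 16 by acylation and alcoholysis through acetoxycarbene 17, which installs the isopropoxy group that an oxonium salt cannot. Salt 16 comes from Cr(CO)6 (13) and vinyllithium 14, via lithium acylate 15. The lithium reagent is made by deprotonating silyl ether 12, which is two steps (reduction to 11, silylation) from dihydropyranone 10. Triisopropylsilyl is preferred to a silyl group with Si–CH3 bonds, which can be metalated competitively.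

**9 from 8, 6, 7 and back to 1 and 2.** The alkyne is cut at C3–C(sp): desilylation of 8, made by Sonogashira coupling of iodochromone 6 with trimethylsilylacetylene (7). Ring C is opened at O1–C2 and C2–C3: iodocyclisation of enaminone 5 from acetophenone 4. Compound 4 is the mono-methyl ether of chroman 3, which is assembled from 2,4,6-trihydroxyacetophenone (1) and isoprene (2). The symmetry of 1 removes one regiochemical question, and the methyl group both fixes which oxygen becomes O1 and serves as the later BCl3-labile protection of the 5-hydroxyl.

## Roads not taken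

**Alternative 1: double C–H coupling of a 2-aryloxychromone.** The cut is the C3–C1' bond of the finished skeleton. Forward, Pd(OAc)2 with AgOAc in pivalic acid would join C3–H of 2-aryloxychromone A2 to the ortho C1'–H of its aryloxy ring and close the furan, giving the 5-methyl 5'-benzyl ether A1. The merits are real. The C2–O–C2' bridge is made earlier by a reliable addition–elimination, the aryloxy ring has only one free ortho C–H so the site of coupling is not in doubt, and the route is more convergent and avoids stoichiometric chromium. In these respects it is better than the chosen plan.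

Its weak points lie elsewhere:
- The coupling needs hot carboxylic acid and a silver oxidant in the presence of the chromene and of a very electron-rich ring B.
- The benzyl group must later be removed without hydrogenating the chromene.
- Above all, the problem of ring B is only moved. Chromenol A3, with its 1,2,4-trioxygenated, regiodefined substitution, still has to be made, and annulating a pyran onto a benzyloxyhydroquinone offers several competing positions.

Against the shorter sequence the chosen plan sets an unambiguous construction of ring B and a chromene that appears only after all oxidations.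

**Alternative 2: biomimetic Dieckmann folding of ring A.** The cut is C4a–C8a of ring A. Forward, LiN(SiMe3)2 would convert the enol-ether-masked chain A5 into a dienolate whose C4a carbon attacks the ester carbon C8a, closing and aromatising ring A as aroylbenzofuran A4. It has two advantages: the free hydroxyl and the methyl ether of ring A are placed with certainty, which the chosen plan obtains only through a selective mono-methylation, and no heavy metal is used.

The weak points are structural. The key step is spent on ring A, the one ring that a cheap commodity phenol already supplies. A5 is a long, fragile poly-β-carbonyl chain that already contains the complete ring B/D benzofuran, so the hard ring must again be made beforehand. A4 is still two operations from the target (oxidation of the benzofuran C2 and closure of O1–C2), on a substrate with a chromene and several electron-rich positions. The chosen plan puts its key step on the hardest ring and needs no late oxidation of a benzofuran.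

**Alternative 3: aryne insertion into a benzofuran-3-carboxylic acid.** The cuts are O1–C8a, C4–C4a and O1–C2, i.e. ring C. Forward, CsF would release an aryne from silyl triflate A7; the carboxylate of 2-chlorobenzofuran acid A8 adds at C8a, the aryl anion takes the acyl group at C4a, and the phenoxide displaces chloride at C2, giving the bis(methoxymethyl) ether A6. This is the most convergent plan, the acetal protecting groups come off under milder acid than BCl3, and the methoxymethoxy group should steer the aryne addition correctly. On these counts it is better than the chosen route.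

Its costs are in the fragments and the key step:
- A7 is an ortho-silyl triflate on a fully substituted ring.
- A8 again needs the regiodefined pentasubstituted ring B, now with a halogen at C2 and an acid at C3.
- The insertion must compete with plain O-arylation at an aryne hindered on both sides.
- The final chloride displacement is activated only by the 3-acyl group.

The overall step count would be similar or higher. The chosen plan answers with a single step that builds ring B from an alkyne, a carbene and carbon monoxide.

Key step: step 10

Assumption: 2,2-dimethyl-2,3-dihydro-4H-pyran-4-one (10) is treated as a purchasable building block; all intermediates carrying the C4'' oxygen are racemic, which is immaterial because this carbon becomes sp2 in step 13.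

## Route

Step 1
Reactants: 1 2,4,6-trihydroxyacetophenone; 2 isoprene (2-methylbuta-1,3-diene)
Product: 3 1-(5,7-dihydroxy-2,2-dimethylchroman-6-yl)ethan-1-one
Conditions: Amberlyst 15, THF–heptane, 65 °C, 1 equiv of 2
Reagents that add atoms: none
Why: Acid-catalysed chromanylation (Friedel–Crafts prenylation at C3, then Markovnikov addition of a phenol oxygen to the tertiary cation); C3 and C5 of 1 are equivalent and the two ortho hydroxyls are hydrogen-bonded to the acetyl group, so the free para oxygen should close the ring, and one equivalent of diene limits double annulation.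

Step 2
Reactants: 3 1-(5,7-dihydroxy-2,2-dimethylchroman-6-yl)ethan-1-one
Product: 4 1-(5-hydroxy-7-methoxy-2,2-dimethylchroman-6-yl)ethan-1-one
Conditions: Me2SO4 (1.0 equiv), K2CO3, acetone, reflux
Reagents that add atoms: dimethyl sulfate, COS(=O)(=O)OC
Why: Williamson methylation under weak base; the C5 hydroxyl is flanked by the ring methylene and holds the chelating hydrogen bond, so the less hindered C7 hydroxyl should be etherified, and a second alkylation is slow once the remaining hydroxyl is locked to the carbonyl.

Step 3
Reactants: 4 1-(5-hydroxy-7-methoxy-2,2-dimethylchroman-6-yl)ethan-1-one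
Product: 6 3-iodo-5-methoxy-8,8-dimethyl-9,10-dihydro-4H,8H-pyrano[2,3-f]chromen-4-one, via enaminone 5 (not isolated)
Conditions: Me2NCH(OMe)2, toluene, 95 °C; evaporate; I2, CHCl3, rt
Reagents that add atoms: N,N-dimethylformamide dimethyl acetal, COC(OC)N(C)C; iodine, II
Why: The acetyl methyl group condenses with the amide acetal to give enaminone 5; iodine adds to its α-carbon, the chelated phenol closes onto the iminium carbon and dimethylamine is lost (enaminone iodocyclisation, the standard route to 3-iodochromones), while the methyl ether excludes the other mode of ring closure.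

Step 4
Reactants: 6 3-iodo-5-methoxy-8,8-dimethyl-9,10-dihydro-4H,8H-pyrano[2,3-f]chromen-4-one; 7 trimethylsilylacetylene
Product: 8 5-methoxy-8,8-dimethyl-3-[(trimethylsilyl)ethynyl]-9,10-dihydro-4H,8H-pyrano[2,3-f]chromen-4-one
Conditions: PdCl2(PPh3)2 (cat.), CuI (cat.), Et3N, THF, rt
Reagents that add atoms: none
Why: Sonogashira coupling of a 3-iodochromone, an activated α-iodo enone, runs at room temperature; a tertiary amine is used because secondary amines add to C2 of chromones.

Step 5
Reactants: 8 5-methoxy-8,8-dimethyl-3-[(trimethylsilyl)ethynyl]-9,10-dihydro-4H,8H-pyrano[2,3-f]chromen-4-one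
Product: 9 3-ethynyl-5-methoxy-8,8-dimethyl-9,10-dihydro-4H,8H-pyrano[2,3-f]chromen-4-one
Conditions: TBAF, AcOH, THF, 0 °C
Reagents that add atoms: none
Why: Fluoride-induced protodesilylation of an alkynylsilane; buffering with acetic acid keeps the medium non-basic so that C2 of the chromone and the terminal alkyne are left alone.

Step 6
Reactants: 10 2,2-dimethyl-2,3-dihydro-4H-pyran-4-one
Product: 11 2,2-dimethyl-3,4-dihydro-2H-pyran-4-ol (racemic)
Conditions: NaBH4, CeCl3·7H2O, MeOH, −78 °C
Reagents that add atoms: none
Why: Luche 1,2-reduction of the vinylogous ester carbonyl, as used for dihydropyranones on the way to glycals; the carbinol centre forms as a racemate, which does not matter because it is destroyed in step 13.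

Step 7
Reactants: 11 2,2-dimethyl-3,4-dihydro-2H-pyran-4-ol (racemic)
Product: 12 [(2,2-dimethyl-3,4-dihydro-2H-pyran-4-yl)oxy]triisopropylsilane (racemic)
Conditions: i-Pr3SiCl, imidazole, DMF, rt
Reagents that add atoms: chlorotriisopropylsilane, CC(C)[Si](Cl)(C(C)C)C(C)C
Why: Standard silylation of a secondary allylic alcohol under basic conditions that avoid allylic ionisation of the enol ether; triisopropylsilyl has no silicon-bound methyl group that could compete in the metalation of step 8.

Step 8
Reactants: 12 [(2,2-dimethyl-3,4-dihydro-2H-pyran-4-yl)oxy]triisopropylsilane (racemic); 13 chromium hexacarbonyl Cr(CO)6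
Product: 16 tetramethylammonium pentacarbonyl{[2,2-dimethyl-4-(triisopropylsilyloxy)-3,4-dihydro-2H-pyran-6-yl]carbonyl}chromate (racemic), via vinyllithium 14 (not isolated), via lithium acylchromate 15 (not isolated)
Conditions: t-BuLi, THF–pentane, −78 to 0 °C; Cr(CO)6, THF, 0 °C to rt; Me4NBr, H2O
Reagents that add atoms: tetramethylammonium bromide, C[N+](C)(C)C.[Br-]
Why: Vinylic α-deprotonation of a cyclic enol ether by t-BuLi is the established entry to 1-lithioglycals and 6-lithiodihydropyrans; the vinyllithium adds to a carbonyl ligand of Cr(CO)6 (first half of the Fischer carbene synthesis) and cation exchange gives an acylchromate salt that can be handled and acylated cleanly.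

Step 9
Reactants: 16 tetramethylammonium pentacarbonyl{[2,2-dimethyl-4-(triisopropylsilyloxy)-3,4-dihydro-2H-pyran-6-yl]carbonyl}chromate (racemic)
Product: 18 pentacarbonyl{[2,2-dimethyl-4-(triisopropylsilyloxy)-3,4-dihydro-2H-pyran-6-yl](propan-2-yloxy)methylidene}chromium (racemic), via acetoxycarbene complex 17 (not isolated)
Conditions: AcBr, CH2Cl2, −40 °C; then i-PrOH, −40 to 0 °C
Reagents that add atoms: propan-2-ol, CC(C)O
Why: O-Acylation of the acylchromate gives an acyloxycarbene complex whose carbene carbon is attacked by the alcohol with loss of acetate, the standard route to alkoxycarbene complexes that oxonium salts cannot deliver; isopropoxy is chosen so that the C5' oxygen can later be freed by BCl3.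

Step 10
Reactants: 9 3-ethynyl-5-methoxy-8,8-dimethyl-9,10-dihydro-4H,8H-pyrano[2,3-f]chromen-4-one; 18 pentacarbonyl{[2,2-dimethyl-4-(triisopropylsilyloxy)-3,4-dihydro-2H-pyran-6-yl](propan-2-yloxy)methylidene}chromium (racemic)
Product: 20 3-[5-hydroxy-2,2-dimethyl-8-(propan-2-yloxy)-4-(triisopropylsilyloxy)chroman-6-yl]-5-methoxy-8,8-dimethyl-9,10-dihydro-4H,8H-pyrano[2,3-f]chromen-4-one (racemic), via tricarbonylchromium arene complex 19 (not isolated)
Conditions: THF, 50 °C, Ar; then air, Et2O, rt
Reagents that add atoms: none
Why: This is a Dötz benzannulation, known for alkenyl(alkoxy)carbene complexes of chromium, 2-dihydropyranyl and glycal-derived ones included, with terminal alkynes. Thermal loss of one cis carbonyl ligand from 18 opens a site for alkyne 9, which inserts into the chromium–carbene bond to give a vinylcarbene; carbonyl insertion then gives a chromium-bound dienylketene. Ring B closes by 6π electrocyclisation of this dienylketene (ketene carbon to the β-carbon of the dihydropyran), and the cyclohexadienone tautomerises to phenol complex 19, which air demetalates to 20. Three bonds form (C5'–C6', C1'–C2', C2'–C3') and all six positions of ring B are fixed at once: C5' with its isopropoxy group from the carbene carbon, C2' with its hydroxyl from carbon monoxide, C1' and C6' from the alkyne, C3' and C4' from the enol ether. The selectivity needed is the direction of alkyne insertion: a terminal alkyne places its unsubstituted carbon next to the carbene carbon, away from the carbonyl ligands, so the chromonyl group ends on C1' beside the new hydroxyl. Phenol formation over cyclopentannulation is favoured by the alkenyl (not aryl) carbene, by chromium and by the coordinating solvent. No stereocentre is created; the silyloxy carbon is a spectator and stays racemic.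

Step 11
Reactants: 20 3-[5-hydroxy-2,2-dimethyl-8-(propan-2-yloxy)-4-(triisopropylsilyloxy)chroman-6-yl]-5-methoxy-8,8-dimethyl-9,10-dihydro-4H,8H-pyrano[2,3-f]chromen-4-one (racemic)
Product: 21 5'-O-isopropyl-5-O-methyl-4''-(triisopropylsilyloxy)-3'',4''-dihydroformosanatin D (racemic; coumaronochromone with ring D as a 4-silyloxy-2,2-dimethylchroman)
Conditions: DDQ (1.1 equiv), dry 1,4-dioxane, rt
Reagents that add atoms: none
Why: Oxidative cyclisation of 2'-hydroxyisoflavones to coumaronochromones with DDQ is a known reaction type; two-electron oxidation of the 4-alkoxyphenol gives a cation delocalised through C1' and C3 onto C2 (stabilised by O1), the C2' oxygen closes the five-membered ring and loss of the C2 proton aromatises the furan, while the neutral medium avoids the base-induced rearrangement to an aroylbenzofuran.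

Step 12
Reactants: 21 5'-O-isopropyl-5-O-methyl-4''-(triisopropylsilyloxy)-3'',4''-dihydroformosanatin D (racemic)
Product: 22 4''-hydroxy-5'-O-isopropyl-5-O-methyl-3'',4''-dihydroformosanatin D (racemic)
Conditions: TBAF, AcOH, THF, 0 °C to rt
Reagents that add atoms: none
Why: Fluoride cleavage of a secondary silyl ether; acetic acid buffering protects the nucleophile-sensitive C2 of the coumaronochromone.

Step 13
Reactants: 22 4''-hydroxy-5'-O-isopropyl-5-O-methyl-3'',4''-dihydroformosanatin D (racemic)
Product: 23 formosanatin D 5'-isopropyl 5-methyl ether
Conditions: p-TsOH·H2O (cat.), toluene, 80 °C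
Reagents that add atoms: none
Why: Acid-catalysed dehydration of a chroman-4-ol is the classical route to 2,2-dimethyl-2H-chromenes; the benzylic cation is stabilised by the two ortho oxygens and can lose a proton only from C3'', and ring E, which lacks the hydroxyl, stays saturated.

Step 14
Reactants: 23 formosanatin D 5'-isopropyl 5-methyl ether
Product: 24 Formosanatin D
Conditions: BCl3, CH2Cl2, −78 to 0 °C; then MeOH, aq NaHCO3
Reagents that add atoms: none
Why: BCl3 cleaves the C5 methyl ether through a six-membered chelate with the C4 carbonyl and cleaves aryl isopropyl ethers at or below 0 °C (Lewis acid ether cleavage), conditions that 2,2-dimethylchromenes and chromans are known to tolerate.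

## Compound list

1 | 2,4,6-trihydroxyacetophenone | CC(=O)c1c(O)cc(O)cc1O | starting material
2 | isoprene (2-methylbuta-1,3-diene) | C=CC(C)=C | starting material
3 | 1-(5,7-dihydroxy-2,2-dimethylchroman-6-yl)ethan-1-one | CC(=O)c1c(O)cc2OC(C)(C)CCc2c1O | intermediate
4 | 1-(5-hydroxy-7-methoxy-2,2-dimethylchroman-6-yl)ethan-1-one | COc1cc2OC(C)(C)CCc2c(O)c1C(C)=O | intermediate
5 | (E)-3-(dimethylamino)-1-(5-hydroxy-7-methoxy-2,2-dimethylchroman-6-yl)prop-2-en-1-one (not isolated) | COc1cc2OC(C)(C)CCc2c(O)c1C(=O)/C=C/N(C)C | intermediate
6 | 3-iodo-5-methoxy-8,8-dimethyl-9,10-dihydro-4H,8H-pyrano[2,3-f]chromen-4-one | Ic1coc2c3c(cc(OC)c2c1=O)OC(C)(C)CC3 | intermediate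
7 | trimethylsilylacetylene | C[Si](C)(C)C#C | starting material
8 | 5-methoxy-8,8-dimethyl-3-[(trimethylsilyl)ethynyl]-9,10-dihydro-4H,8H-pyrano[2,3-f]chromen-4-one | C[Si](C)(C)C#Cc1coc2c3c(cc(OC)c2c1=O)OC(C)(C)CC3 | intermediate
9 | 3-ethynyl-5-methoxy-8,8-dimethyl-9,10-dihydro-4H,8H-pyrano[2,3-f]chromen-4-one | C#Cc1coc2c3c(cc(OC)c2c1=O)OC(C)(C)CC3 | intermediate
10 | 2,2-dimethyl-2,3-dihydro-4H-pyran-4-one | CC1(C)CC(=O)C=CO1 | starting material
11 | 2,2-dimethyl-3,4-dihydro-2H-pyran-4-ol (racemic) | CC1(C)CC(O)C=CO1 | intermediate
12 | [(2,2-dimethyl-3,4-dihydro-2H-pyran-4-yl)oxy]triisopropylsilane (racemic) | CC1(C)CC(O[Si](C(C)C)(C(C)C)C(C)C)C=CO1 | intermediate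
13 | chromium hexacarbonyl, Cr(CO)6 | O=C=[Cr](=C=O)(=C=O)(=C=O)(=C=O)=C=O | starting material
14 | [2,2-dimethyl-4-(triisopropylsilyloxy)-3,4-dihydro-2H-pyran-6-yl]lithium (racemic, not isolated) | [Li]C1=CC(O[Si](C(C)C)(C(C)C)C(C)C)CC(C)(C)O1 | intermediate
15 | lithium pentacarbonyl{[2,2-dimethyl-4-(triisopropylsilyloxy)-3,4-dihydro-2H-pyran-6-yl]carbonyl}chromate (racemic, not isolated) | [Li+].[O-]C(=[Cr](=C=O)(=C=O)(=C=O)(=C=O)=C=O)C1=CC(O[Si](C(C)C)(C(C)C)C(C)C)CC(C)(C)O1 | intermediate
16 | tetramethylammonium pentacarbonyl{[2,2-dimethyl-4-(triisopropylsilyloxy)-3,4-dihydro-2H-pyran-6-yl]carbonyl}chromate (racemic) | C[N+](C)(C)C.[O-]C(=[Cr](=C=O)(=C=O)(=C=O)(=C=O)=C=O)C1=CC(O[Si](C(C)C)(C(C)C)C(C)C)CC(C)(C)O1 | intermediate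
17 | pentacarbonyl{(acetyloxy)[2,2-dimethyl-4-(triisopropylsilyloxy)-3,4-dihydro-2H-pyran-6-yl]methylidene}chromium (racemic, not isolated) | CC(=O)OC(=[Cr](=C=O)(=C=O)(=C=O)(=C=O)=C=O)C1=CC(O[Si](C(C)C)(C(C)C)C(C)C)CC(C)(C)O1 | intermediate
18 | pentacarbonyl{[2,2-dimethyl-4-(triisopropylsilyloxy)-3,4-dihydro-2H-pyran-6-yl](propan-2-yloxy)methylidene}chromium (racemic) | CC(C)OC(=[Cr](=C=O)(=C=O)(=C=O)(=C=O)=C=O)C1=CC(O[Si](C(C)C)(C(C)C)C(C)C)CC(C)(C)O1 | intermediate
19 | tricarbonylchromium η6-complex of phenol 20 on ring B (racemic, not isolated; metal fragment written as a separate component) | CC(C)Oc1cc(-c2coc3c4c(cc(OC)c3c2=O)OC(C)(C)CC4)c(O)c2c1OC(C)(C)CC2O[Si](C(C)C)(C(C)C)C(C)C.O=C=[Cr](=C=O)=C=O | intermediate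
20 | 3-[5-hydroxy-2,2-dimethyl-8-(propan-2-yloxy)-4-(triisopropylsilyloxy)chroman-6-yl]-5-methoxy-8,8-dimethyl-9,10-dihydro-4H,8H-pyrano[2,3-f]chromen-4-one (racemic) | CC(C)Oc1cc(-c2coc3c4c(cc(OC)c3c2=O)OC(C)(C)CC4)c(O)c2c1OC(C)(C)CC2O[Si](C(C)C)(C(C)C)C(C)C | intermediate
21 | 5'-O-isopropyl-5-O-methyl-4''-(triisopropylsilyloxy)-3'',4''-dihydroformosanatin D (racemic) | CC1(C)CC(O[Si](C(C)C)(C(C)C)C(C)C)c2c(c(OC(C)C)cc3c2oc2oc4c5c(cc(OC)c4c(=O)c23)OC(C)(C)CC5)O1 | intermediate
22 | 4''-hydroxy-5'-O-isopropyl-5-O-methyl-3'',4''-dihydroformosanatin D (racemic) | CC1(C)CC(O)c2c(c(OC(C)C)cc3c2oc2oc4c5c(cc(OC)c4c(=O)c23)OC(C)(C)CC5)O1 | intermediate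
23 | formosanatin D 5'-isopropyl 5-methyl ether | CC1(C)C=Cc2c(c(OC(C)C)cc3c2oc2oc4c5c(cc(OC)c4c(=O)c23)OC(C)(C)CC5)O1 | intermediate
24 | Formosanatin D | CC1(C)C=Cc2c(c(O)cc3c2oc2oc4c5c(cc(O)c4c(=O)c23)OC(C)(C)CC5)O1 | target

Total step count: 14. Longest linear sequence: 10 steps (steps 1–5, then 10–14); the carbene branch (steps 6–9) joins at step 10.

## Least certain steps

**Step 10 (key step).** The most likely failure is slow or misdirected alkyne insertion. The alkyne is conjugated to an electron-poor chromone, so carbene 18 may decompose thermally before it inserts, and the chromone carbonyl may coordinate chromium in the vinylcarbene and divert it before carbonyl insertion. Fallback: keep the benzannulation but change the alkyne. Carbene 18 is heated with commercial ethynylboronic acid pinacol ester, a small and electronically neutral terminal alkyne. The boryl group should take the position next to the new hydroxyl, giving 2-[5-hydroxy-2,2-dimethyl-8-(propan-2-yloxy)-4-(triisopropylsilyloxy)chroman-6-yl]-4,4,5,5-tetramethyl-1,3,2-dioxaborolane F1. Suzuki–Miyaura coupling of this with iodochromone 6 (Pd(PPh3)4, K3PO4, dioxane–water, moderate temperature to limit base contact of the product) then installs the chromone. The fallback sets out from 18 (with 6 from step 3) and returns at 20.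

**Step 11.** The most likely failure is dealkylative over-oxidation. The oxidised 4-isopropoxyphenol may lose its isopropyl group and collapse to the para-quinone faster than the C2' oxygen closes onto C2. A second risk is hydride abstraction at the benzylic silyloxy carbon if excess oxidant is present. Fallback: make the quinone on purpose and close the furan without further oxidation.
- (NH4)2Ce(NO3)6 in aqueous MeCN at 0 °C converts 20 into the 2-(chromon-3-yl)-1,4-benzoquinone F2.
- BF3·OEt2 (or CF3CO2H) in CH2Cl2 should then induce cycloisomerisation. The acid-bound C5' carbonyl draws electron density from the chromone enol ether, the C2' carbonyl oxygen captures the resulting C2 cation and proton loss aromatises. This is an extrapolation, not established chemistry on this ring system. It follows the acid-promoted closure of aryl-1,4-benzoquinones to hydroxydibenzofurans and is the proton analogue of the mechanism of step 11. It gives 5-O-methyl-4''-(triisopropylsilyloxy)-3'',4''-dihydroformosanatin D F3.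
- The conditions of steps 12 and 13 give 4''-hydroxy-5-O-methyl-3'',4''-dihydroformosanatin D F4 and formosanatin D 5-methyl ether F5. F5 would form directly if the Lewis acid also ionises the benzylic silyl ether.
- BCl3 at −78 °C then cleaves only the chelated methyl ether.

The fallback sets out from 20 and returns at 24.

**Step 14.** The most likely failure is acid-mediated addition to, or oligomerisation of, the chromene double bond, and opening of the allylic tertiary ether of ring D, before the isopropyl ether is fully cleaved at 0 °C. Fallback: dealkylate while ring D is a ketone and form the alkene last.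
- Alcohol 22 is oxidised (MnO2, CH2Cl2) to the chroman-4-one, 5'-O-isopropyl-5-O-methyl-4''-oxo-3'',4''-dihydroformosanatin D F6.
- BCl3 then gives 4''-oxo-3'',4''-dihydroformosanatin D F7.
- NaBH4 in MeOH reduces the aryl ketone in preference to the chelated, vinylogous-carbonate C4 carbonyl, giving 4''-hydroxy-3'',4''-dihydroformosanatin D F8.
- p-TsOH in toluene dehydrates F8 to the chromene.

The fallback sets out from 22 and returns at 24.

**Step 9.** The most likely failure is decomposition of the thermally labile acetoxycarbene 17, or acid-induced loss of the allylic silyloxy group by the liberated acetic acid, before alcoholysis is complete. Fallback: direct O-alkylation of acylchromate 16 with isopropyl trifluoromethanesulfonate (made from propan-2-ol and Tf2O with a hindered pyridine) in CH2Cl2 at low temperature. This is the oxygen-alkylation mode of the Fischer synthesis and bypasses 17. It sets out from 16 and returns at 18 without any new compound (entry F0).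

**Step 1.** The most likely failure is loss of regiocontrol in the ring closure (cyclisation onto an ortho oxygen, giving the 8-acetyl isomer) together with double annulation. Fallback: fix the ring oxygen before the carbon–carbon bond is made.
- Selective alkylation of the most acidic para hydroxyl of 1 with 3-chloro-3-methylbut-1-yne (K2CO3, KI, CuI cat., acetone) gives 1-[2,6-dihydroxy-4-(2-methylbut-3-yn-2-yloxy)phenyl]ethan-1-one F9.
- Thermal propargyl Claisen rearrangement and ring closure (xylene, reflux) gives 1-(5,7-dihydroxy-2,2-dimethyl-2H-chromen-6-yl)ethan-1-one F10.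
- Hydrogenation (H2, Pd/C, EtOAc) saturates the chromene.

The fallback sets out from 1 and returns at 3.

**Step 2.** The most likely failure is methylation at the wrong (C5) hydroxyl, or double methylation, since both hydroxyls are ortho to the acetyl group. Fallback: reverse the selectivity problem. Exhaustive methylation (excess Me2SO4, K2CO3) gives 1-(5,7-dimethoxy-2,2-dimethylchroman-6-yl)ethan-1-one F11. One equivalent of BCl3 at −78 °C then removes a single ortho methyl group by chelation, preferentially the more hindered one next to the ring methylene. The fallback sets out from 3 and returns at 4.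

## Further compounds

F1 | step 10 | 2-[5-hydroxy-2,2-dimethyl-8-(propan-2-yloxy)-4-(triisopropylsilyloxy)chroman-6-yl]-4,4,5,5-tetramethyl-1,3,2-dioxaborolane (racemic) | CC(C)Oc1cc(B2OC(C)(C)C(C)(C)O2)c(O)c2c1OC(C)(C)CC2O[Si](C(C)C)(C(C)C)C(C)C
F2 | step 11 | 2-(chromon-3-yl)-1,4-benzoquinone of ring B with the 4-(triisopropylsilyloxy)chroman ring D (racemic) | O=C1C=C(c2coc3c4c(cc(OC)c3c2=O)OC(C)(C)CC4)C(=O)C2=C1OC(C)(C)CC2O[Si](C(C)C)(C(C)C)C(C)C
F3 | step 11 | 5-O-methyl-4''-(triisopropylsilyloxy)-3'',4''-dihydroformosanatin D (racemic) | CC1(C)CC(O[Si](C(C)C)(C(C)C)C(C)C)c2c(c(O)cc3c2oc2oc4c5c(cc(OC)c4c(=O)c23)OC(C)(C)CC5)O1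
F4 | step 11 | 4''-hydroxy-5-O-methyl-3'',4''-dihydroformosanatin D (racemic) | CC1(C)CC(O)c2c(c(O)cc3c2oc2oc4c5c(cc(OC)c4c(=O)c23)OC(C)(C)CC5)O1
F5 | step 11 | formosanatin D 5-methyl ether | CC1(C)C=Cc2c(c(O)cc3c2oc2oc4c5c(cc(OC)c4c(=O)c23)OC(C)(C)CC5)O1
F6 | step 14 | 5'-O-isopropyl-5-O-methyl-4''-oxo-3'',4''-dihydroformosanatin D | CC1(C)CC(=O)c2c(c(OC(C)C)cc3c2oc2oc4c5c(cc(OC)c4c(=O)c23)OC(C)(C)CC5)O1
F7 | step 14 | 4''-oxo-3'',4''-dihydroformosanatin D | CC1(C)CC(=O)c2c(c(O)cc3c2oc2oc4c5c(cc(O)c4c(=O)c23)OC(C)(C)CC5)O1
F8 | step 14 | 4''-hydroxy-3'',4''-dihydroformosanatin D (racemic) | CC1(C)CC(O)c2c(c(O)cc3c2oc2oc4c5c(cc(O)c4c(=O)c23)OC(C)(C)CC5)O1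
F0 | step 9 | none | none
F9 | step 1 | 1-[2,6-dihydroxy-4-(2-methylbut-3-yn-2-yloxy)phenyl]ethan-1-one | CC(=O)c1c(O)cc(OC(C)(C)C#C)cc1O
F10 | step 1 | 1-(5,7-dihydroxy-2,2-dimethyl-2H-chromen-6-yl)ethan-1-one | CC(=O)c1c(O)cc2OC(C)(C)C=Cc2c1O
F11 | step 2 | 1-(5,7-dimethoxy-2,2-dimethylchroman-6-yl)ethan-1-one | COc1cc2OC(C)(C)CCc2c(OC)c1C(C)=O
A1 | alternative 1 | formosanatin D 5-methyl 5'-benzyl ether | CC1(C)C=Cc2c(c(OCc3ccccc3)cc3c2oc2oc4c5c(cc(OC)c4c(=O)c23)OC(C)(C)CC5)O1
A2 | alternative 1 | 2-{[8-(benzyloxy)-2,2-dimethyl-2H-chromen-5-yl]oxy}-5-methoxy-8,8-dimethyl-9,10-dihydro-4H,8H-pyrano[2,3-f]chromen-4-one | O=c1cc(Oc2ccc(OCc3ccccc3)c3OC(C)(C)C=Cc23)oc2c3CCC(C)(C)Oc3cc(OC)c12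
A3 | alternative 1 | 8-(benzyloxy)-2,2-dimethyl-2H-chromen-5-ol | Oc1ccc(OCc2ccccc2)c2OC(C)(C)C=Cc12
A4 | alternative 2 | (5-hydroxy-7-methoxy-2,2-dimethylchroman-6-yl)(ring B/D benzofuran-3-yl)methanone, 5'-methoxymethyl ether | CC1(C)C=Cc2c(c(OCOC)cc3c(C(=O)c4c(OC)cc5OC(C)(C)CCc5c4O)coc23)O1
A5 | alternative 2 | methyl 2-[(1E)-2-methoxy-4-oxo-4-(ring B/D benzofuran-3-yl)but-1-en-1-yl]-6,6-dimethyl-5,6-dihydro-4H-pyran-3-carboxylate | COC(=O)C1=C(/C=C(\CC(=O)c2coc3c2cc(OCOC)c2OC(C)(C)C=Cc32)OC)OC(C)(C)CC1
A6 | alternative 3 | formosanatin D 5,5'-bis(methoxymethyl) ether | CC1(C)C=Cc2c(c(OCOC)cc3c2oc2oc4c5c(cc(OCOC)c4c(=O)c23)OC(C)(C)CC5)O1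
A7 | alternative 3 | 7-(methoxymethoxy)-2,2-dimethyl-6-(trimethylsilyl)chroman-5-yl trifluoromethanesulfonate | COCOc1cc2OC(C)(C)CCc2c(OS(=O)(=O)C(F)(F)F)c1[Si](C)(C)C
A8 | alternative 3 | ring B/D 2-chloro-5-(methoxymethoxy)benzofuran-3-carboxylic acid with the 2,2-dimethyl-2H-pyran fused at C6–O/C7 | OC(=O)c1c(Cl)oc2c1cc(OCOC)c1OC(C)(C)C=Cc21
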